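All constants are made up; no experiment stands behind them.

Leave the flasks shut.

the same everywhere: J 0.050 M; X 0.100 M; Z 0.050 M; time 3.0 h

|  | temperature | remark |
|---|---|---|
| alder | 75 °C |  |
| elm | 90 °C |  |
| maple | 105 °C |  |
| birch |  | at 75 °C until 50 min, from then on at 105 °C |

- the flask with the highest amount of E.J, in percent of the J and Z together charged ("all alike" if they lie within 1.5 percentage points) (alder / elm / maple / birch / all alike)
- final E.J, as a percentage of the J and Z together charged, in alder
- final E.J, as a percentage of the J and Z together charged, in elm
- final E.J, as a percentage of the J and Z together charged, in maple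
- final E.J, as a percentage of the J and Z together charged, in birch

- E is single-handed; J and Z are mirror images of each other, charged as a racemate, each of them at the stated concentration
- solid, in amounts per volume of the solution: X
- the list of constants is for 90 °C, to be carried to other temperatures by the activation energies and enthalpies
- at the start none of X is in solution
- the handed part of E does not stay in what it makes, so the products of the two hands are mirror images too

    E + J → E.J (k1 = 18.8 M⁻¹ min⁻¹, Ea1 = 45.0 kJ mol⁻¹)
    E.J ⇌ E.Z (k2 = 0.0791 min⁻¹, Ea2 = 105 kJ mol⁻¹)
    J ⇌ Z (k3 = 0.317 min⁻¹, Ea3 = 111 kJ mol⁻¹)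
    E + Z → E.Z (k4 = 1.27 M⁻¹ min⁻¹, Ea4 = 85.0 kJ mol⁻¹)
    X ⇌ E, rate k5*(cs5 - [E]) while solid is left; crystals form when [E] > cs5 (cs5 = 21 mM, k5 = 1.33 min⁻¹)
    E ⇌ L (K6 = 9.9, k6 = 0.0123 min⁻¹, Ea6 = 116 kJ mol⁻¹, ΔH6 = 8.00 kJ mol⁻¹)
    (constants at 90 °C)

I reckoned what would stand in them from ratios of rates, because time drops out of a ratio. Steps 1 and 4 each use one E and one J or Z to make one product, so product formed per E so used stayed at one whatever the clock said, while E standing free or held as L made none. The X charged, 0.100 M, matched J and Z together, 0.100 M, so neither side was charged in excess. The second ratio, E.J formed over E.Z formed, began at 14.8 in elm, the selectivity factor at that flask's temperature, since [J] and [Z] started equal. I did not bank on it, because step 2 levels E.J and E.Z with a half-life of 0.327 h in alder, far shorter than the 3.0 h of the run, and it ran 18 times faster in maple than in alder.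

So I carried 50.0 % forward: the ceiling on E.J, which is half the X charged divided by the J and Z charged, good once step 2 has relaxed and while X does not exceed J and Z together. I expected to find [E.J] and [E.Z] level and a little under that ceiling, with some J and Z unreacted and some E held as L. The X charge was the thing not to touch, since the ceiling moves in proportion to it. Temperature does not enter the ceiling, so I saw no reason to change the heating.

The forecast read all alike, with 48.6 % in alder, 47.9 % in elm, 47.3 % in maple and 48.5 % in birch, on the ground that “E.J ends at about half of the product in every flask”.

The flasks gave all alike: 48.9 % in alder, 48.1 % in elm, 47.7 % in maple and 48.5 % in birch. Alder held 0 % of its X at 3.00 h, with E.J at 48.9 % and E.Z at 48.3 %. Against the ceiling of 50.0 %, alder stood 1.1 percentage points short and maple 2.3 points short, and at the asked time E.J stood below it in each flask, though birch had held 56.7 % at 0.833 h, before E.J and E.Z had levelled.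

The neighbour flask, alder with 0.060 M of X, had a ceiling of 30.0 % by the same division. It ended with E.J at 29.8 %, E.Z at 29.7 % and J at 20.3 %.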